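**Design of a synthesis of 3,4,6-tribromo-2-(5-bromo-2-hydroxyphenoxy)phenol (15)**

Atom labels used throughout: ring B is the tribrominated ring, with C1 the hydroxyl carbon, C2 the ether carbon, C3/C4/C6 the brominated carbons and C5 the only CH. Ring A is the monobrominated ring, with C1' the hydroxyl carbon, C2' the ether carbon and C4' the brominated carbon.

## The problem

Target 15 is a diaryl ether of two ortho-oxygenated phenols and has no stereocentre, so the task is purely one of regiochemistry and chemoselectivity. Ring A (C1' hydroxyl, C2' ether oxygen, C4' bromine para to the hydroxyl) is trivial: this pattern can be bought as 5-bromo-2-methoxyphenol (6). Ring B is the difficulty. Its bromines at C4 and C6 are para and ortho to the C1 hydroxyl and can come from phenol-directed electrophilic bromination. The bromine at C3 is meta to that hydroxyl and cannot be set this way. The ether carbon C2 is flanked on both sides, by the hydroxyl carbon and by C3–Br. A copper-mediated ether coupling at C2 would therefore be slow and would have to discriminate between several C–Br bonds. The four aryl bromides rule out reductive conditions, indiscriminate metal–halogen exchange and cross-coupling catalysts late in the route. The two electron-rich phenols over-brominate easily; ring A in particular has a free position (C6') ortho to its hydroxyl, so this oxygen must stay masked until ring B is fully brominated. The feature that opens the route is the contiguous array C1(O)–C2(OAr)–C3(Br). An ether oxygen and a bromine on adjacent carbons are what a nucleophile and an electrophile leave behind across an aryne C2≡C3. The C1 oxygen can be carried as a boryl group, which steers the nucleophile to C2 and is later oxidised to the hydroxyl.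

## Retrosynthesis

**15 to 14.** The O–CH3 bond of ring A is the last one formed in the backward sense, and the target is traced to methyl ether 14. The ring A hydroxyl is kept masked because, once free, its ortho position C6' would take bromine as readily as ring B. A methyl ether is preferred to a benzyl or silyl group because this oxygen must pass through Grignard reagents, alkaline peroxide and bromine, and because phenol 6 is sold with it. The forward step is a Lewis-acid demethylation, which must leave the diaryl ether and four C–Br bonds alone.

**14 to 13.** The C4–Br and C6–Br bonds are cut, leading to monobromophenol 13. These two carbons are the only ones activated by the C1 hydroxyl, and C5 is meta to it, so ring B can take exactly two bromines. The forward reaction has only to stop before the anisole-type ring A reacts. Doing this bromination earlier is not possible, because before 13 ring B has no free hydroxyl to direct it.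

**13 to 12.** The C1–O bond is traded for a C1–B bond, giving pinacol boronate 12. The boryl group is inert to the organomagnesium chemistry that precedes it and is converted to the hydroxyl by a standard oxidation. It is also the element that controls the key step.

**12 to 5, 6 and 7 (key disconnection).** The O–C2 and C3–Br bonds are cut together. Boronate 12 is seen as the product of aryloxy-bromination of 3-borylbenzyne 10, which comes from iodo triflate 5 by iodine–magnesium exchange (giving 9) and loss of triflate. Phenol 6 is used as its chloromagnesium salt 8, which adds to C2 to give arylmagnesium 11, and 1,2-dibromotetrachloroethane (7) delivers bromine to C3. The neighbouring cuts are weaker. An Ullmann-type O–C2 coupling would face a doubly ortho-substituted halide and competing C–Br sites. A nucleophilic aromatic substitution would need an extra activating group that must then be converted to the hydroxyl. Neither would place the C3 bromine in the same operation. The precursors are as simple as they can be: a trisubstituted benzene, a commercial phenol and a commercial bromine donor. The forward reaction has to show three things. The phenoxide must add next to boron. Only the aryl iodide of 5 may undergo exchange, not the bromide of 8. Arylmagnesium 11 must survive until it meets 7.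

**5 to 4 to 1.** The S–O bond of triflate 5 is cut to give phenol 4, and the C–B bond of 4 is cut to give 2,6-diiodophenol (1). The forward sequence is deprotonation to phenoxide 2, a single iodine–magnesium exchange to the C,O-dimagnesiated species 3, and capture with a boron electrophile. This is preferred to electrophilic iodination of an ortho-borylphenol, which would favour the position para to the hydroxyl and risk ipso-iododeboronation. Starting from the symmetric diiodide fixes the iodine ortho to oxygen from the outset.

## Roads not taken

**Alternative 1: ring A by ketone–vinamidinium benzannulation.**
- Cut: ring A is opened across C2'–C3' and C5'–C6' into aryloxyacetone A2, which carries the complete ring B as its methyl ether, and 2-bromovinamidinium salt A3.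
- Forward key step: a double condensation under a strong alkoxide base with loss of two amine molecules would close ring A and give phenol A1, one demethylation away from 15.
- Merits: the plan is convergent, the ring A bromine position is fixed by the central carbon of A3 and not by directing effects, and no selective bromination is needed at the end.
- Weak points:
  - The benzannulation is asked of a ketone whose methyl group is unactivated, where stalling after the first condensation and self-condensation are likely. The strong base also meets a tribromoaryl ether.
  - More seriously, A2 derives from phenol A4, which contains the whole difficulty of the target: a bromine beside the ether carbon and meta to the other oxygen, while the position para to the free hydroxyl must stay unbrominated. Electrophilic bromination of a catechol monoether goes first to that para position, so A4 needs a multistep synthesis of its own.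
  - The ring-forming event is spent on the ring that can be bought intact as 6.
- Comparison: this road is better in its endgame, because nothing after the key step depends on telling two electron-rich rings apart, and its key step uses no organometallic next to C–Br bonds. The chosen plan sets against this that it solves the C3 bromine and the hindered ether in one operation and reaches 15 in six steps from three purchasable compounds.

**Alternative 2: ring A from a 2-pyrone and an aryl ethynyl ether.**
- Cut: ring A is opened across C1'–C2' and C3'–C4' into 3-acetoxy-2-pyrone A6 and ethynyl ether A7.
- Forward key step: a thermal [4+2] cycloaddition followed by decarboxylative aromatisation would give acetate A5. Acetate cleavage, bromination para to the freed hydroxyl (giving A1) and demethylation would follow.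
- Merits: the polarised cycloaddition should place the two oxygens on adjacent carbons, the aromatisation is irreversible, and the late bromination of ring A is reliable because ring B is by then fully deactivated.
- Weak points:
  - Aryl ethynyl ethers such as A7 are labile and are usually made by strong-base or organolithium eliminations, which a tribromoarene will not survive.
  - The pyrone is only a moderately reactive diene and would need high temperature.
  - A7 again has to come from A4, so the ring B problem is untouched.
  - Three steps follow the key step.
- Comparison: this road is longer and leaves the real difficulty unsolved. Its only advantage over the chosen plan is that each individual reaction type is known.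

**Alternative 3: ring B from a cyclohexane-1,3-dione.**
- Cut: ring B is built from acyclic material by disconnecting C2–C3 of keto ester A9.
- Forward key step: a Claisen cyclisation of the aryloxy-bearing enolate onto the ester would give dione A8. One carbonyl would then become the vinyl bromide (A10), and dehydrogenation would give phenol 13 of the chosen route.
- Merits: it builds the right ring, the oxygen and bromine flanking the ether carbon are placed without ambiguity by the 1,3-dione, only one enolate can close a six-membered ring, and every step is classical with no organometallic near an aryl bromide.
- Weak points: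
  - Step count: A9 needs a bromomethyl ketone of a glutarate half-ester and an alkylation, then cyclisation, bromide formation and aromatisation, about six or seven steps to 13 against four in the chosen route.
  - 2-Aryloxy-1,3-diones are prone to retro-Claisen cleavage.
  - Aromatising A10 is a change of oxidation level that usually costs a halogenation–elimination sequence.
- Comparison: step for step this road is the more reliable, and that is conceded. The chosen plan sets brevity and convergence against it, and holds a known-chemistry fallback for its one unprecedented step.

Key step: step 3

Remark on the chemistry: magnesium species are drawn as monomeric chloromagnesium compounds, although in THF with LiCl they are aggregates.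

## Route

Step 1
Reactants: 1 2,6-diiodophenol
Product: 4 2-iodo-6-(4,4,5,5-tetramethyl-1,3,2-dioxaborolan-2-yl)phenol, via chloromagnesium 2,6-diiodophenoxide 2 (not isolated), via C-magnesiated iodophenoxide 3 (not isolated)
Conditions: MeMgCl (1.0 equiv), LiCl (1.0 equiv), THF, −30 °C; iPrMgCl (1.1 equiv), −30 °C to rt; iPrOBpin (2 equiv), −30 °C to rt; aq NH4Cl
Reagents that add atoms: 2-isopropoxy-4,4,5,5-tetramethyl-1,3,2-dioxaborolane (iPrOBpin), CC(C)OB1OC(C)(C)C(C)(C)O1
Why: Deprotonation with MeMgCl in the presence of LiCl gives a soluble magnesium phenoxide, a substrate class on which iodine–magnesium exchange with iPrMgCl is established for unprotected iodophenols; the first exchange makes the ring too electron-rich for a second, and the arylmagnesium 3 is captured by the boron electrophile (halogen–magnesium exchange followed by borylation).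

Step 2
Reactants: 4 2-iodo-6-(4,4,5,5-tetramethyl-1,3,2-dioxaborolan-2-yl)phenol
Product: 5 2-iodo-6-(4,4,5,5-tetramethyl-1,3,2-dioxaborolan-2-yl)phenyl trifluoromethanesulfonate
Conditions: Tf2O, pyridine, CH2Cl2, 0 °C
Reagents that add atoms: trifluoromethanesulfonic anhydride, O=S(=O)(OS(=O)(=O)C(F)(F)F)C(F)(F)F
Why: Standard O-triflation of a phenol; 2,6-disubstituted phenols are routinely triflated under these conditions, and the pinacol boronate and the aryl iodide are inert to them.

Step 3
Reactants: 5 2-iodo-6-(4,4,5,5-tetramethyl-1,3,2-dioxaborolan-2-yl)phenyl trifluoromethanesulfonate; 6 5-bromo-2-methoxyphenol; 7 1,2-dibromo-1,1,2,2-tetrachloroethane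
Product: 12 2-[3-bromo-2-(5-bromo-2-methoxyphenoxy)phenyl]-4,4,5,5-tetramethyl-1,3,2-dioxaborolane, via chloromagnesium 5-bromo-2-methoxyphenoxide 8 (not isolated), via magnesiated aryl triflate 9 (not isolated), via 3-(pinacolboryl)benzyne 10 (not isolated), via aryloxy arylmagnesium chloride 11 (not isolated)
Conditions: 6 (2.5 equiv), iPrMgCl·LiCl (2.5 equiv), THF, 0 °C; then 5 (1.0 equiv), −78 °C; iPrMgCl·LiCl (1.05 equiv), −78 to −20 °C; then 7 (3 equiv), −78 °C to rt
Reagents that add atoms: none
Why: Proposed new method: a three-component aryloxy-bromination of a 3-borylbenzyne with a magnesium phenoxide, closest to the known ortho-selective addition of amines to 3-borylbenzynes and to the addition of magnesium thiolates and amides to Grignard-generated arynes followed by electrophilic quench. Phenol 6 is first converted completely into its chloromagnesium salt 8 so that no proton source remains, and iodine–magnesium exchange on 5 at −78 °C then gives the ortho-magnesiated triflate 9, which loses MgCl(OTf) on warming to form aryne 10 across C2–C3. The electropositive boryl group at C1 distorts the aryne so that C2 is the flatter, more electrophilic carbon, and coordination of the phenoxide oxygen to boron would deliver it to the same carbon, so the O–C2 bond forms next to boron and magnesium ends up at C3 in 11. Arylmagnesium 11 then attacks a bromine of 7, which collapses to tetrachloroethene, and the C3–Br bond is formed. No ring is closed and no stereocentre is created. The step needs regioselective addition (secured by the boryl group), chemoselective exchange of the iodide of 5 over the bromide of 8 and over attack at boron (secured by the low temperature and by only a slight excess of iPrMgCl·LiCl, which also leaves no free Grignard reagent to add to the aryne), and capture of 11 by bromine and not by a proton (secured by full deprotonation of 6 and anhydrous conditions).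

Step 4
Reactants: 12 2-[3-bromo-2-(5-bromo-2-methoxyphenoxy)phenyl]-4,4,5,5-tetramethyl-1,3,2-dioxaborolane
Product: 13 3-bromo-2-(5-bromo-2-methoxyphenoxy)phenol
Conditions: 30% aq H2O2, NaOH, THF/H2O, 0 °C to rt
Reagents that add atoms: hydrogen peroxide, OO
Why: Oxidation of an arylboronic ester with alkaline hydrogen peroxide: hydroperoxide adds to boron, the aryl group migrates from boron to oxygen at the same carbon and hydrolysis frees the phenol; aryl bromides, the diaryl ether and the methyl ether are untouched.

Step 5
Reactants: 13 3-bromo-2-(5-bromo-2-methoxyphenoxy)phenol
Product: 14 3,4,6-tribromo-2-(5-bromo-2-methoxyphenoxy)phenol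
Conditions: Br2 (2.1 equiv), AcOH, rt
Reagents that add atoms: bromine, BrBr
Why: Electrophilic aromatic bromination directed by the free hydroxyl: C4 (para) and C6 (ortho) are the only positions it activates, C5 is meta to it and ends up between two bromines, and the anisole-type ring A is far less reactive than a phenol, so two equivalents of bromine should stop at 14.

Step 6
Reactants: 14 3,4,6-tribromo-2-(5-bromo-2-methoxyphenoxy)phenol
Product: 15 3,4,6-tribromo-2-(5-bromo-2-hydroxyphenoxy)phenol
Conditions: BBr3 (3 equiv), CH2Cl2, −78 °C to rt; then H2O
Reagents that add atoms: none
Why: Lewis-acid cleavage of an aryl methyl ether with BBr3 (coordination at oxygen, bromide attack at the methyl group); diaryl ethers and aryl bromides are stable to the reagent and the boron aryloxides are hydrolysed on aqueous work-up.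

## Compound list

1 | 2,6-diiodophenol | Oc1c(I)cccc1I | starting material
2 | chloromagnesium 2,6-diiodophenoxide | Cl[Mg]Oc1c(I)cccc1I | intermediate
3 | chloromagnesium 2-(chloromagnesio)-6-iodophenoxide | Cl[Mg]Oc1c(I)cccc1[Mg]Cl | intermediate
4 | 2-iodo-6-(4,4,5,5-tetramethyl-1,3,2-dioxaborolan-2-yl)phenol | CC1(C)OB(OC1(C)C)c1cccc(I)c1O | intermediate
5 | 2-iodo-6-(4,4,5,5-tetramethyl-1,3,2-dioxaborolan-2-yl)phenyl trifluoromethanesulfonate | CC1(C)OB(OC1(C)C)c1cccc(I)c1OS(=O)(=O)C(F)(F)F | intermediate
6 | 5-bromo-2-methoxyphenol | COc1ccc(Br)cc1O | starting material
7 | 1,2-dibromo-1,1,2,2-tetrachloroethane | BrC(Cl)(Cl)C(Cl)(Cl)Br | starting material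
8 | chloromagnesium 5-bromo-2-methoxyphenoxide | COc1ccc(Br)cc1O[Mg]Cl | intermediate
9 | [3-(4,4,5,5-tetramethyl-1,3,2-dioxaborolan-2-yl)-2-(trifluoromethanesulfonyloxy)phenyl]magnesium chloride | CC1(C)OB(OC1(C)C)c1cccc([Mg]Cl)c1OS(=O)(=O)C(F)(F)F | intermediate
10 | 3-(4,4,5,5-tetramethyl-1,3,2-dioxaborolan-2-yl)benzyne (2-(2,3-didehydrophenyl) pinacol boronate) | CC1(C)OB(OC1(C)C)C1=CC=CC#C1 | intermediate
11 | [2-(5-bromo-2-methoxyphenoxy)-3-(4,4,5,5-tetramethyl-1,3,2-dioxaborolan-2-yl)phenyl]magnesium chloride | COc1ccc(Br)cc1Oc1c([Mg]Cl)cccc1B1OC(C)(C)C(C)(C)O1 | intermediate
12 | 2-[3-bromo-2-(5-bromo-2-methoxyphenoxy)phenyl]-4,4,5,5-tetramethyl-1,3,2-dioxaborolane | COc1ccc(Br)cc1Oc1c(Br)cccc1B1OC(C)(C)C(C)(C)O1 | intermediate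
13 | 3-bromo-2-(5-bromo-2-methoxyphenoxy)phenol | COc1ccc(Br)cc1Oc1c(Br)cccc1O | intermediate
14 | 3,4,6-tribromo-2-(5-bromo-2-methoxyphenoxy)phenol | COc1ccc(Br)cc1Oc1c(O)c(Br)cc(Br)c1Br | intermediate
15 | 3,4,6-tribromo-2-(5-bromo-2-hydroxyphenoxy)phenol | Oc1ccc(Br)cc1Oc1c(O)c(Br)cc(Br)c1Br | target

## Step count and risk

Total steps: 6. Longest linear sequence: 6 steps, from 2,6-diiodophenol (1); compounds 6 and 7 enter in step 3.

**Step 3 (key step, new method).**
- What may go wrong:
  - The aggregated magnesium phenoxide may be too weak a nucleophile, so that the aryne is consumed by self-reaction or by residual isopropyl Grignard reagent.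
  - Regiocontrol may erode if steric repulsion by the pinacolboryl group outweighs its electronic bias and the phenoxide adds at C3.
  - The arylmagnesium may be protonated before it is brominated; that would leave C3 without a bromine, which no later electrophilic step can add.
- Fallback (known chemistry): it sets out from phenol 6 and comes back to the route at phenol 13. Nucleophilic aromatic substitution of 6 on commercial 3-bromo-2-fluorobenzaldehyde (K2CO3, DMF, 100 °C), where the fluoride is activated by the ortho formyl group, should give 3-bromo-2-(5-bromo-2-methoxyphenoxy)benzaldehyde F1. Baeyer–Villiger oxidation with mCPBA in CH2Cl2 would convert the aldehyde into 3-bromo-2-(5-bromo-2-methoxyphenoxy)phenyl formate F2. Methanolysis (catalytic K2CO3, MeOH) then releases 13, after which steps 5 and 6 follow unchanged.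

**Step 1.**
- What may go wrong: the iodine–magnesium exchange on the electron-rich, aggregated magnesium phenoxide may be incomplete, or the boron electrophile may be sequestered at the phenoxide oxygen, so that protodeiodinated phenol is recovered after work-up.
- Fallback: it sets out from 1 and comes back at 4. The hydroxyl is protected with chloromethyl methyl ether and iPr2NEt to give 1,3-diiodo-2-(methoxymethoxy)benzene F3. A single exchange with iPrMgCl·LiCl at −40 °C gives [3-iodo-2-(methoxymethoxy)phenyl]magnesium chloride F4, which is quenched with iPrOBpin to give 2-[3-iodo-2-(methoxymethoxy)phenyl]-4,4,5,5-tetramethyl-1,3,2-dioxaborolane F5. Acetal cleavage with HCl in methanol returns phenol 4.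

**Step 5.**
- What may go wrong: ring A may be brominated in competition (at the position ortho to its methoxy group or para to the ether oxygen) before the second bromine has entered ring B, which is already deactivated by one bromine; the result would be a mixture that is hard to separate.
- Fallback: it sets out from 13 and comes back at 14. The single exhaustive bromination is replaced by two reagent-controlled monobrominations. The para-selective reagent nBu4NBr3 in CH2Cl2/MeOH should give 3,4-dibromo-2-(5-bromo-2-methoxyphenoxy)phenol F6, which is purified. Amine-catalysed ortho-bromination with N-bromosuccinimide and catalytic iPr2NH in CH2Cl2 then places the C6 bromine and gives 14.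

## Further compounds

F1 | step 3 | 3-bromo-2-(5-bromo-2-methoxyphenoxy)benzaldehyde | COc1ccc(Br)cc1Oc1c(Br)cccc1C=O
F2 | step 3 | 3-bromo-2-(5-bromo-2-methoxyphenoxy)phenyl formate | COc1ccc(Br)cc1Oc1c(Br)cccc1OC=O
F3 | step 1 | 1,3-diiodo-2-(methoxymethoxy)benzene | COCOc1c(I)cccc1I
F4 | step 1 | [3-iodo-2-(methoxymethoxy)phenyl]magnesium chloride | COCOc1c(I)cccc1[Mg]Cl
F5 | step 1 | 2-[3-iodo-2-(methoxymethoxy)phenyl]-4,4,5,5-tetramethyl-1,3,2-dioxaborolane | COCOc1c(I)cccc1B1OC(C)(C)C(C)(C)O1
F6 | step 5 | 3,4-dibromo-2-(5-bromo-2-methoxyphenoxy)phenol | COc1ccc(Br)cc1Oc1c(O)ccc(Br)c1Br
A1 | alternative 1 | 4-bromo-2-(2,3,5-tribromo-6-methoxyphenoxy)phenol | COc1c(Br)cc(Br)c(Br)c1Oc1cc(Br)ccc1O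
A2 | alternative 1 | 1-(2,3,5-tribromo-6-methoxyphenoxy)propan-2-one | CC(=O)COc1c(OC)c(Br)cc(Br)c1Br
A3 | alternative 1 | 2-bromo-1,3-bis(dimethylamino)trimethinium hexafluorophosphate | CN(C)C=C(Br)C=[N+](C)C.F[P-](F)(F)(F)(F)F
A4 | alternative 1 | 2,3,5-tribromo-6-methoxyphenol | COc1c(Br)cc(Br)c(Br)c1O
A5 | alternative 2 | 2-(2,3,5-tribromo-6-methoxyphenoxy)phenyl acetate | CC(=O)Oc1ccccc1Oc1c(OC)c(Br)cc(Br)c1Br
A6 | alternative 2 | 2-oxo-2H-pyran-3-yl acetate (3-acetoxy-2-pyrone) | CC(=O)OC1=CC=COC1=O
A7 | alternative 2 | 1,2,5-tribromo-3-(ethynyloxy)-4-methoxybenzene | C#COc1c(OC)c(Br)cc(Br)c1Br
A8 | alternative 3 | 2-(5-bromo-2-methoxyphenoxy)cyclohexane-1,3-dione | COc1ccc(Br)cc1OC1C(=O)CCCC1=O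
A9 | alternative 3 | methyl 6-(5-bromo-2-methoxyphenoxy)-5-oxohexanoate | COC(=O)CCCC(=O)COc1cc(Br)ccc1OC
A10 | alternative 3 | 3-bromo-2-(5-bromo-2-methoxyphenoxy)cyclohex-2-en-1-one | COc1ccc(Br)cc1OC1=C(Br)CCCC1=O
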